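Atom numbering: the indene numbering of the target is used for the ring carbons of every intermediate, monocyclic ones included (ring A: C1, C2, C3, C3a, C7a; ring B: C3a, C4, C5, C6, C7, C7a; side chain on C6: C1′ to C4′).

## The problem

Zyggomphic acid B (23) is a 3a,6,7,7a-tetrahydro-3H-indene in which a cyclopentene (ring A, C1=C2, ethyl on C1) is fused trans across C3a–C7a to a cyclohexene (ring B, C4=C5, methyl on C4). Five contiguous stereocentres run C3–C3a–C7a–C7–C6. C6 (methyl, dienyl) and C7 (methyl, carboxyl) are adjacent quaternary carbons, with the two methyls cis to each other and the dienyl cis to the carboxyl. Control can be relayed: the two C7 substituents can tell the faces of C7a apart, C7a then places its partner at C3a trans, and once the trans fusion locks ring B the C7 methyl is axial and should send an incoming group at C6 to the opposite face. Only C3, outside ring B, has no neighbour that sets it reliably and needs a reagent. The carboxyl sits between two fully substituted carbons and cannot be unmasked by acyl substitution; the free acid is γ,δ-unsaturated towards both C4=C5 and the styryl diene, so protic acid invites lactonisation or diene isomerisation. C3a is epimerisable for as long as C4 is a carbonyl. The feature that opens the synthesis is ring B itself: with oxygen in place of the C4 methyl it is a reduced benzoate, tert-butyl 1-methyl-4-oxocyclohexa-2,5-diene-1-carboxylate (4). In 4, C7 is not yet stereogenic, the two enone arms are enantiotopic, and C7a is β and C3a α to the C4 carbonyl. A conjugate addition at C7a with capture of the enolate at C3a therefore attaches both ring A carbons, makes C7 stereogenic without a bond being formed to it, and leaves the second enone arm for C6 and, through the C4 oxygen, for the C4 methyl.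

## Retrosynthesis

**23 ⇒ 21 (ester oxygen–tert-butyl bond).** The acid is carried as tert-butyl ester 21 and released last by cleavage at the alkyl–oxygen bond, the only site not blocked by the two quaternary carbons. A tert-butyl ester is also the ester that survives dissolving metal, Grignard, alane and organolithium steps and is large enough to bias the faces of ring B. The forward reaction must be non-protic and buffered.

**21 ⇒ 20 ⇒ 18 (C4–CH3).** Removing the C4 methyl leads to enol triflate 20 and behind it to silyl enol ether 18 of a C4 ketone. The neighbouring option, adding a methyl nucleophile to the ketone and dehydrating, would leave the alkene position (C4=C5, C3a=C4 or exocyclic) to chance and put C3a at risk. The enol derivative fixes the alkene where the enolate is born. The forward reaction is a palladium-catalysed methyl coupling on a hindered alkenyl triflate.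

**18 ⇒ 13 + 16 (C6–C1′).** The side chain is cut from C6 as a conjugate addition of dienylalane 16 to β-methyl enone 13, the enolate being captured as 18. The reverse order (dienyl first, methyl last) is rejected: the second group to arrive at C6 enters axially, anti to the axial C7 methyl, and the target has the dienyl on that face. Building the chain from a one-carbon unit at a neopentyl position would cost several steps. This cut removes eleven carbons and one quaternary centre, and it asks for a quaternary carbon to be made next to another one.

**16 ⇒ 15 ⇒ 14 (C2′–CH3 and the carbon–aluminium bond).** Alane 16 is the syn methylmetalation product of enyne 15, which fixes the trisubstituted alkene geometry without an olefination. Enyne 15 is one carbon away from cinnamaldehyde 14.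

**13 ⇒ 12 ⇒ 11 (C6–CH3).** The C6 methyl comes from conjugate methylation of enone 11 to enol ether 12 and re-oxidation to 13. No stereocentre created here survives, so the pair of steps only has to be clean.

**11 ⇒ 10 (C1=C2).** Ring A is opened at its alkene to trans-2,3-dialkenyl cyclohexenone 10. Cutting here and not at C7a–C1 or C3a–C3 saves those two bonds for the stereodefining step. The trans relation of the alkenyl groups becomes the trans ring fusion that annulations through cis-fused transition states do not give. The forward reaction is a ring-closing metathesis between a 1,1-disubstituted and a 1,2-disubstituted alkene.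

**10 ⇒ 4 + 6 + 8 (C7a–C1 and C3a–C3, key disconnection).** Both bonds from ring B to ring A carbons are cut together, giving achiral dienone 4, Grignard reagent 6 and racemic allylic acetate 8. Forming them on one enolate avoids regenerating it and lets the new C7a substituent place C3a. The precursor has no stereocentre. The forward reaction needs arm selection by a chiral copper catalyst, face selection by the C7 substituents, anti allylation, and a chiral palladium catalyst for C3.

**4 ⇒ 3 ⇒ 1; 6 ⇐ 5; 8 ⇐ 7.** Dienone 4 is the oxidation product of diene 3, itself the reductive methylation product of tert-butyl benzoate 1 (C7–CH3 bond). Reagent 6 comes from bromide 5 and acetate 8 from alcohol 7.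

## Roads not taken

**Alternative 1:** The C6–C7 bond is cut. In the forward step a tertiary ester enolate at C7, carried on a finished ring A in keto ester A2 (the (2Z,4E,6E)-trienoyl chain on C3a), would add to C6 in a 6-endo-trig Michael closure and give ring B ketone A1.
- Merits: the bond between the two quaternary carbons is made intramolecularly, where entropy helps most. The whole side chain arrives with the acceptor. A1 already has the C4 ketone for the methyl.
- Weak points: A2 needs ring A with C3, C3a and C7a set, and there is no comparably direct enantioselective entry to it. The configurations at C7 and C6 depend on the geometry of an acyclic ester enolate and on a Z trisubstituted enone that isomerises readily under base. The trienone offers its 1,6- and 1,8-positions to the enolate. An adduct with vicinal quaternary carbons can revert. C3a is epimerisable under the same base.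
- Comparison: if it worked, A1 would deliver in one step what the chosen route needs steps 7, 8 and 11 for, and in that respect it is the better plan. The chosen plan sets against this that both C6 bonds form under a predictable axial-attack rule on a rigid bicycle, that C7 never depends on an enolate geometry, and that everything starts from achiral bulk chemicals.

**Alternative 2:** The C1=C2 alkene is cut. Monocyclic β-methyl enone A4 (butenyl on C7a, pentenyl on C3a) would be closed by a ruthenium carbene to bicyclic enone A3 with loss of propene.
- Merits: the reaction is robust and tolerant, the ring fusion is inherited from A4, and a trisubstituted enone alkene does not interfere. As a single step it is safer than the chosen key step, which couples three components under two catalysts.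
- Weak points: it creates no stereocentre. C3, C3a, C7 and C7a must all be present in A4, so the plan names the easy bond and leaves the origin of A4 open; any answer leads back to an enolate allylation of the kind chosen.
- Comparison: the two plans do not conflict. A3 is the same compound as 13, and the same metathesis is step 6 of the chosen route, run one stage earlier on 10. The chosen order gives a rigid bicycle for both additions at C6; the order of this alternative is kept as the fallback for step 6. Against its lower risk the chosen plan sets one step that accounts for four stereocentres from an achiral dienone.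

**Alternative 3:** The C7–C7a bond and the C5=C6 alkene are cut. β-Keto ester A6 would add through its α-carbon to enone A7 under a chiral catalyst, and aldol condensation of the new methyl ketone onto the acetyl carbonyl would give cyclohexenone A5 with C7 set.
- Merits: enantioselective Michael additions of α-substituted β-keto esters to vinyl ketones are among the best-established routes to a quaternary stereocentre. The materials are cheap and the step scales. A5 already contains the C6 methyl enone that the chosen route spends steps 7 and 8 on. In these respects it is better.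
- Weak points: the aldol half has two six-membered modes, and the wanted one requires attack on the hindered acetyl carbonyl next to the quaternary carbon. In A5, C7a and C3a are bare methylenes, so the ring must be dehydrogenated to a dienone before the conjugate addition–allylation of step 5 can be run anyway. That addition would rely on C7 alone for the face at C7a, with no arm selection by a catalyst.
- Comparison: the step count to 13 would be similar. The chosen plan sets against the cheaper source of absolute configuration a symmetrical dienone with no regiochemical ambiguity and one step that fixes four stereocentres.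

Key step: step 5

Assumption: the ligand antipodes that lead to the drawn C7a and C3 configurations in step 5 are assigned by test reactions.

## Route

Step 1
Reactants: 1 tert-butyl benzoate
Product: 3 tert-butyl 1-methylcyclohexa-2,5-diene-1-carboxylate, via lithium dienolate 2 (not isolated)
Conditions: Li (2.2 equiv), NH3(l)/THF, −78 °C; then MeI, −78 °C → rt
Reagents that add atoms: iodomethane, CI
Why: Birch reduction gives the cross-conjugated ester dienolate 2 (ammonia protonates C4), which is methylated at the α-carbon (Birch reductive alkylation); the tert-butyl ester resists amide attack and over-reduction, and no stereocentre is formed.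

Step 2
Reactants: 3 tert-butyl 1-methylcyclohexa-2,5-diene-1-carboxylate
Product: 4 tert-butyl 1-methyl-4-oxocyclohexa-2,5-diene-1-carboxylate
Conditions: CrO3, 3,5-dimethylpyrazole, CH2Cl2, −20 °C
Reagents that add atoms: chromium trioxide, O=[Cr](=O)=O
Why: Allylic oxidation of the doubly allylic methylene by the CrO3–dimethylpyrazole complex; the quaternary carbon blocks aromatisation, so the cross-conjugated dienone is the expected outlet.

Step 3
Reactants: 5 2-bromobut-1-ene
Product: 6 but-1-en-2-ylmagnesium bromide (titrated solution)
Conditions: Mg turnings, I2 (cat.), 2-MeTHF, 45 °C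
Reagents that add atoms: magnesium, [Mg]
Why: Grignard formation by insertion of magnesium into the alkenyl C–Br bond; 2-methyltetrahydrofuran keeps the reagent compatible with the copper step.

Step 4
Reactants: 7 (E)-pent-3-en-2-ol (racemic)
Product: 8 (E)-pent-3-en-2-yl acetate (racemic)
Conditions: Ac2O, Et3N, DMAP (cat.), CH2Cl2, 0 °C → rt
Reagents that add atoms: acetic anhydride, CC(=O)OC(C)=O
Why: DMAP-catalysed O-acylation; the racemate suffices because both enantiomers ionise to the same symmetrical allyl complex in step 5.

Step 5
Reactants: 4 tert-butyl 1-methyl-4-oxocyclohexa-2,5-diene-1-carboxylate; 6 but-1-en-2-ylmagnesium bromide; 8 (E)-pent-3-en-2-yl acetate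
Product: 10 tert-butyl (1S,5S,6R)-6-(but-1-en-2-yl)-1-methyl-4-oxo-5-[(2R,3E)-pent-3-en-2-yl]cyclohex-2-ene-1-carboxylate, via bromomagnesium dienolate 9 (not isolated)
Conditions: Cu(OTf)2 (5 mol %), BINOL/bis(1-phenylethyl)amine phosphoramidite (10 mol %, diastereomer with the axis unlike both amine centres, antipode that gives 9), 6 (1.05 equiv, slow addition), 2-MeTHF/Et2O, −78 °C; then Pd2(dba)3 (2.5 mol %), BINAP (6 mol %, antipode chosen for the C3 configuration of 10), 8 (1.5 equiv), THF, −78 → 0 °C; aq NH4Cl
Reagents that add atoms: none
Why: Copper-catalysed asymmetric conjugate addition with palladium-catalysed allylation of the enolate in the same flask; the closest known types are tandem enantioselective 1,4-addition/allylic alkylation of cyclic enones and the desymmetrisation of 4,4-disubstituted cyclohexadienones. Cu(OTf)2 is reduced by 6 to monovalent copper, whose phosphoramidite-bound alkenyl complex binds one enantiotopic enone arm, adds oxidatively to a trivalent β-cuprio enolate and reductively eliminates the C7a–C1 bond, leaving dienolate 9. Zerovalent palladium with BINAP ionises either enantiomer of 8 to the same syn,syn-1,3-dimethylallyl complex of divalent palladium, which 9 attacks from outside at C3a to form C3a–C3 with the E alkene retained. No ring is closed. C7a is set by the copper ligand (choice of arm) together with the substrate (the alkenyl group enters the face of the C7 methyl, away from the bulkier tert-butyl ester), and by that choice C7 becomes stereogenic without a bond being made to it. C3a is set by the substrate, the allyl unit approaching anti to the new C7a substituent, and C3 by the palladium ligand, which decides which allyl terminus is attacked. The step needs 1,4- over 1,2-addition (copper catalysis at −78 °C with slow addition), a single addition (the second arm is tied up in the cross-conjugated dienolate until quench) and C-allylation at C3a (the only enolate carbon that can become sp3, C5 being vinylic). Holding 6 near one equivalent keeps copper-mediated substitution of the acetate from competing.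

Step 6
Reactants: 10 tert-butyl (1S,5S,6R)-6-(but-1-en-2-yl)-1-methyl-4-oxo-5-[(2R,3E)-pent-3-en-2-yl]cyclohex-2-ene-1-carboxylate
Product: 11 tert-butyl (3R,3aS,7S,7aR)-1-ethyl-3,7-dimethyl-4-oxo-3a,4,7,7a-tetrahydro-3H-indene-7-carboxylate
Conditions: second-generation Grubbs catalyst RuCl2(=CHPh)(PCy3)(H2IMes) (5 mol %), CH2Cl2 (5 mM), 40 °C
Reagents that add atoms: none
Why: Ring-closing olefin metathesis: the ruthenium carbene loads at the propenyl group and closes ring A onto the 1,1-disubstituted alkene with loss of propene, giving the trisubstituted C1=C2; the trans relation of the alkenyl groups in 10 becomes the trans ring fusion, and the electron-poor enone alkene should stay out.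

Step 7
Reactants: 11 tert-butyl (3R,3aS,7S,7aR)-1-ethyl-3,7-dimethyl-4-oxo-3a,4,7,7a-tetrahydro-3H-indene-7-carboxylate
Product: 12 tert-butyl (3R,3aS,6S,7S,7aR)-1-ethyl-3,6,7-trimethyl-4-[(trimethylsilyl)oxy]-3a,6,7,7a-tetrahydro-3H-indene-7-carboxylate (used crude)
Conditions: MeMgBr, CuBr·SMe2 (10 mol %), Me3SiCl, HMPA, THF, −78 °C; Et3N, pentane, cold aq NaHCO3
Reagents that add atoms: methylmagnesium bromide, C[Mg]Br; chlorotrimethylsilane, C[Si](C)(C)Cl
Why: Copper-catalysed conjugate addition of the methyl Grignard reagent accelerated by Me3SiCl, which captures the enolate regiospecifically as the C4–C5 enol ether; attack at C6 should be axial, anti to the axial C7 methyl, but C6 becomes trigonal again in step 8, so either epimer serves.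

Step 8
Reactants: 12 tert-butyl (3R,3aS,6S,7S,7aR)-1-ethyl-3,6,7-trimethyl-4-[(trimethylsilyl)oxy]-3a,6,7,7a-tetrahydro-3H-indene-7-carboxylate
Product: 13 tert-butyl (3R,3aS,7R,7aR)-1-ethyl-3,6,7-trimethyl-4-oxo-3a,4,7,7a-tetrahydro-3H-indene-7-carboxylate
Conditions: Pd(OAc)2 (1.1 equiv), MeCN, rt
Reagents that add atoms: none
Why: Saegusa–Ito oxidation: the silyl enol ether gives a divalent palladium enolate at C5, which loses the C6 hydride and restores the enone with the C6 methyl in place; no stereocentre is touched.

Step 9
Reactants: 14 (E)-cinnamaldehyde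
Product: 15 (E)-but-1-en-3-yn-1-ylbenzene
Conditions: Me3SiCHN2, LDA, THF, −78 °C → rt
Reagents that add atoms: (trimethylsilyl)diazomethane, C[Si](C)(C)C=[N+]=[N-]
Why: Colvin rearrangement: the lithiated silyldiazomethane adds to the aldehyde, Peterson-type loss of silanolate and then of N2 gives an alkylidene carbene, and a 1,2-hydrogen shift delivers the terminal alkyne; the E styryl alkene is untouched.

Step 10
Reactants: 15 (E)-but-1-en-3-yn-1-ylbenzene
Product: 16 dimethyl[(1E,3E)-2-methyl-4-phenylbuta-1,3-dien-1-yl]alane (solution in Et2O)
Conditions: Me3Al (2 equiv), Cp2ZrCl2 (20 mol %), CH2Cl2, 0 °C → rt; volatiles and excess Me3Al removed in vacuo; Et2O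
Reagents that add atoms: trimethylaluminium, C[Al](C)C
Why: Zirconium-catalysed carboalumination of a terminal alkyne: syn addition of methyl and aluminium with aluminium on the terminal carbon fixes the 1E geometry of the trisubstituted alkene; the styryl alkene does not react.

Step 11
Reactants: 13 tert-butyl (3R,3aS,7R,7aR)-1-ethyl-3,6,7-trimethyl-4-oxo-3a,4,7,7a-tetrahydro-3H-indene-7-carboxylate; 16 dimethyl[(1E,3E)-2-methyl-4-phenylbuta-1,3-dien-1-yl]alane
Product: 18 tert-butyl (3R,3aS,6S,7R,7aR)-1-ethyl-3,6,7-trimethyl-6-[(1E,3E)-2-methyl-4-phenylbuta-1,3-dien-1-yl]-4-[(trimethylsilyl)oxy]-3a,6,7,7a-tetrahydro-3H-indene-7-carboxylate, via dimethylaluminium enolate 17 (not isolated)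
Conditions: 16 (2 equiv), copper thiophene-2-carboxylate Cu(O2CC4H3S) (10 mol %), 2,2′-biphenol N,N-diisopropylphosphoramidite (11 mol %), Et2O, −30 → 0 °C; then Me3SiOTf, −78 °C; Et3N, pentane, cold aq NaHCO3
Reagents that add atoms: trimethylsilyl trifluoromethanesulfonate, C[Si](C)(C)OS(=O)(=O)C(F)(F)F
Why: Copper-catalysed conjugate addition of an alkenylalane to a β,β-disubstituted enone, a known way to quaternary carbons in which the Lewis-acidic aluminium activates the carbonyl and the alkenyl group transfers in preference to methyl; in the trans-fused enone the C7 methyl is axial, so the dienyl group should enter C6 axially on the opposite face, cis to the ester, which is the target configuration; Me3SiOTf at −78 °C captures the aluminium enolate as the C4–C5 enol ether and should leave the tert-butyl ester alone at that temperature.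

Step 12
Reactants: 18 tert-butyl (3R,3aS,6S,7R,7aR)-1-ethyl-3,6,7-trimethyl-6-[(1E,3E)-2-methyl-4-phenylbuta-1,3-dien-1-yl]-4-[(trimethylsilyl)oxy]-3a,6,7,7a-tetrahydro-3H-indene-7-carboxylate
Product: 20 tert-butyl (3R,3aS,6S,7R,7aR)-1-ethyl-3,6,7-trimethyl-6-[(1E,3E)-2-methyl-4-phenylbuta-1,3-dien-1-yl]-4-{[(trifluoromethyl)sulfonyl]oxy}-3a,6,7,7a-tetrahydro-3H-indene-7-carboxylate, via lithium enolate 19 (not isolated)
Conditions: MeLi, THF, 0 °C; then PhNTf2, −78 → 0 °C
Reagents that add atoms: N-phenylbis(trifluoromethanesulfonimide), O=S(=O)(N(c1ccccc1)S(=O)(=O)C(F)(F)F)C(F)(F)F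
Why: Cleavage of the trimethylsilyl enol ether by MeLi regenerates the regiodefined lithium enolate, which is O-sulfonylated by the triflimide (enol triflate formation); the double bond stays at C4–C5 because C3a is never deprotonated, and the shielded ester does not react with MeLi.

Step 13
Reactants: 20 tert-butyl (3R,3aS,6S,7R,7aR)-1-ethyl-3,6,7-trimethyl-6-[(1E,3E)-2-methyl-4-phenylbuta-1,3-dien-1-yl]-4-{[(trifluoromethyl)sulfonyl]oxy}-3a,6,7,7a-tetrahydro-3H-indene-7-carboxylate
Product: 21 tert-butyl (3R,3aS,6S,7R,7aR)-1-ethyl-3,4,6,7-tetramethyl-6-[(1E,3E)-2-methyl-4-phenylbuta-1,3-dien-1-yl]-3a,6,7,7a-tetrahydro-3H-indene-7-carboxylate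
Conditions: Me2Zn (2 equiv), Pd(PPh3)4 (5 mol %), THF, 0 → 45 °C
Reagents that add atoms: dimethylzinc, C[Zn]C
Why: Negishi coupling: zerovalent palladium inserts into the alkenyl C–O bond, methyl is transferred from zinc and reductive elimination puts the methyl on C4; ester, diene and ring A alkene are inert.

Step 14
Reactants: 21 tert-butyl (3R,3aS,6S,7R,7aR)-1-ethyl-3,4,6,7-tetramethyl-6-[(1E,3E)-2-methyl-4-phenylbuta-1,3-dien-1-yl]-3a,6,7,7a-tetrahydro-3H-indene-7-carboxylate
Product: 23 zyggomphic acid B, via trimethylsilyl ester 22 (not isolated)
Conditions: Me3SiOTf, 2,6-lutidine, CH2Cl2, 0 °C → rt; then pH 5 aqueous buffer, 0 °C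
Reagents that add atoms: none
Why: Silyl triflate-mediated cleavage of a tert-butyl ester: O-silylation of the carbonyl and loss of the tert-butyl cation as 2-methylpropene give silyl ester 22, which is hydrolysed on work-up; ionisation at the tert-butyl group sidesteps the blocked acyl carbon, and the lutidine buffer avoids the free protic acid that could lactonise the γ,δ-unsaturated acid or isomerise the diene.

## Compound list

1 | tert-butyl benzoate | CC(C)(C)OC(=O)c1ccccc1 | starting material
2 | lithium dienolate of tert-butyl cyclohexa-2,5-diene-1-carboxylate | [Li+].CC(C)(C)OC([O-])=C1C=CCC=C1 | intermediate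
3 | tert-butyl 1-methylcyclohexa-2,5-diene-1-carboxylate | CC1(C=CCC=C1)C(=O)OC(C)(C)C | intermediate
4 | tert-butyl 1-methyl-4-oxocyclohexa-2,5-diene-1-carboxylate | CC1(C=CC(=O)C=C1)C(=O)OC(C)(C)C | intermediate
5 | 2-bromobut-1-ene | CCC(Br)=C | starting material
6 | but-1-en-2-ylmagnesium bromide | CCC(=C)[Mg]Br | intermediate
7 | (E)-pent-3-en-2-ol (racemic) | C/C=C/C(C)O | starting material
8 | (E)-pent-3-en-2-yl acetate (racemic) | C/C=C/C(C)OC(C)=O | intermediate
9 | tert-butyl (1S,6R)-4-[(bromomagnesio)oxy]-6-(but-1-en-2-yl)-1-methylcyclohexa-2,4-diene-1-carboxylate | C1=CC(O[Mg]Br)=C[C@H](C(=C)CC)[C@@]1(C)C(=O)OC(C)(C)C | intermediate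
10 | tert-butyl (1S,5S,6R)-6-(but-1-en-2-yl)-1-methyl-4-oxo-5-[(2R,3E)-pent-3-en-2-yl]cyclohex-2-ene-1-carboxylate | C1=CC(=O)[C@@H]([C@H](C)/C=C/C)[C@H](C(=C)CC)[C@@]1(C)C(=O)OC(C)(C)C | intermediate
11 | tert-butyl (3R,3aS,7S,7aR)-1-ethyl-3,7-dimethyl-4-oxo-3a,4,7,7a-tetrahydro-3H-indene-7-carboxylate | CCC1=C[C@@H](C)[C@@H]2C(=O)C=C[C@](C)(C(=O)OC(C)(C)C)[C@@H]12 | intermediate
12 | tert-butyl (3R,3aS,6S,7S,7aR)-1-ethyl-3,6,7-trimethyl-4-[(trimethylsilyl)oxy]-3a,6,7,7a-tetrahydro-3H-indene-7-carboxylate | CCC1=C[C@@H](C)[C@@H]2C(O[Si](C)(C)C)=C[C@H](C)[C@](C)(C(=O)OC(C)(C)C)[C@@H]12 | intermediate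
13 | tert-butyl (3R,3aS,7R,7aR)-1-ethyl-3,6,7-trimethyl-4-oxo-3a,4,7,7a-tetrahydro-3H-indene-7-carboxylate | CCC1=C[C@@H](C)[C@@H]2C(=O)C=C(C)[C@](C)(C(=O)OC(C)(C)C)[C@@H]12 | intermediate
14 | (E)-cinnamaldehyde | O=C/C=C/c1ccccc1 | starting material
15 | (E)-but-1-en-3-yn-1-ylbenzene | C#C/C=C/c1ccccc1 | intermediate
16 | dimethyl[(1E,3E)-2-methyl-4-phenylbuta-1,3-dien-1-yl]alane | C[Al](C)/C=C(C)/C=C/c1ccccc1 | intermediate
17 | tert-butyl (3R,3aS,6S,7R,7aR)-4-[(dimethylalumanyl)oxy]-1-ethyl-3,6,7-trimethyl-6-[(1E,3E)-2-methyl-4-phenylbuta-1,3-dien-1-yl]-3a,6,7,7a-tetrahydro-3H-indene-7-carboxylate | CCC1=C[C@@H](C)[C@@H]2C(O[Al](C)C)=C[C@](C)(/C=C(C)/C=C/c3ccccc3)[C@](C)(C(=O)OC(C)(C)C)[C@@H]12 | intermediate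
18 | tert-butyl (3R,3aS,6S,7R,7aR)-1-ethyl-3,6,7-trimethyl-6-[(1E,3E)-2-methyl-4-phenylbuta-1,3-dien-1-yl]-4-[(trimethylsilyl)oxy]-3a,6,7,7a-tetrahydro-3H-indene-7-carboxylate | CCC1=C[C@@H](C)[C@@H]2C(O[Si](C)(C)C)=C[C@](C)(/C=C(C)/C=C/c3ccccc3)[C@](C)(C(=O)OC(C)(C)C)[C@@H]12 | intermediate
19 | lithium (3R,3aS,6S,7R,7aR)-7-(tert-butoxycarbonyl)-1-ethyl-3,6,7-trimethyl-6-[(1E,3E)-2-methyl-4-phenylbuta-1,3-dien-1-yl]-3a,6,7,7a-tetrahydro-3H-inden-4-olate | [Li+].CCC1=C[C@@H](C)[C@@H]2C([O-])=C[C@](C)(/C=C(C)/C=C/c3ccccc3)[C@](C)(C(=O)OC(C)(C)C)[C@@H]12 | intermediate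
20 | tert-butyl (3R,3aS,6S,7R,7aR)-1-ethyl-3,6,7-trimethyl-6-[(1E,3E)-2-methyl-4-phenylbuta-1,3-dien-1-yl]-4-{[(trifluoromethyl)sulfonyl]oxy}-3a,6,7,7a-tetrahydro-3H-indene-7-carboxylate | CCC1=C[C@@H](C)[C@@H]2C(OS(=O)(=O)C(F)(F)F)=C[C@](C)(/C=C(C)/C=C/c3ccccc3)[C@](C)(C(=O)OC(C)(C)C)[C@@H]12 | intermediate
21 | tert-butyl (3R,3aS,6S,7R,7aR)-1-ethyl-3,4,6,7-tetramethyl-6-[(1E,3E)-2-methyl-4-phenylbuta-1,3-dien-1-yl]-3a,6,7,7a-tetrahydro-3H-indene-7-carboxylate | CCC1=C[C@@H](C)[C@@H]2C(C)=C[C@](C)(/C=C(C)/C=C/c3ccccc3)[C@](C)(C(=O)OC(C)(C)C)[C@@H]12 | intermediate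
22 | trimethylsilyl (3R,3aS,6S,7R,7aR)-1-ethyl-3,4,6,7-tetramethyl-6-[(1E,3E)-2-methyl-4-phenylbuta-1,3-dien-1-yl]-3a,6,7,7a-tetrahydro-3H-indene-7-carboxylate | CCC1=C[C@@H](C)[C@@H]2C(C)=C[C@](C)(/C=C(C)/C=C/c3ccccc3)[C@](C)(C(=O)O[Si](C)(C)C)[C@@H]12 | intermediate
23 | zyggomphic acid B, (3R,3aS,6S,7R,7aR)-1-ethyl-3,4,6,7-tetramethyl-6-[(1E,3E)-2-methyl-4-phenylbuta-1,3-dien-1-yl]-3a,6,7,7a-tetrahydro-3H-indene-7-carboxylic acid | CCC1=C[C@@H](C)[C@@H]2C(C)=C[C@](C)(/C=C(C)/C=C/c3ccccc3)[C@](C)(C(=O)O)[C@@H]12 | target

## Step count and least certain steps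

Total: 14 steps. Longest linear sequence: 10 steps (1, 2, 5, 6, 7, 8, 11, 12, 13, 14, from tert-butyl benzoate). The side branches are steps 3 and 4 (partners for step 5) and steps 9 and 10 (dienylalane).

**Step 5 (key step).** The second half is the most likely to fail. The hindered bromomagnesium dienolate may react slowly with the 1,3-dimethylallyl palladium complex, which can then be lost to diene by β-hydride elimination. Control at C3 may be poor if the bulky chiral nucleophile and the chiral ligand are mismatched. Residual copper and Grignard reagent can consume the acetate. The face preference at C7a also rests on a modest steric difference between methyl and ester, which a one-pot run gives no chance to correct.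
Fallback: separate the two bond formations and change the allylation metal. Setting out from 4 and 6, the same copper-catalysed addition run in the presence of Me3SiCl gives silyl dienol ether F1, which can be purified and assayed for arm and face selectivity. F1 is then allylated under iridium catalysis ([Ir(cod)Cl]2, chiral phosphoramidite, CsF/ZnF2, DME) with (E)-but-2-en-1-yl methyl carbonate F2 (from (E)-but-2-en-1-ol and methyl chloroformate). This known reaction type gives the branched product and fixes the allylic stereocentre through the catalyst, while the enolate face is still governed by C7a. It gives vinyl analogue F3, which differs from 10 only in carrying vinyl in place of propenyl on C3. Ring-closing metathesis of F3 under the conditions of step 6, now with loss of ethene, comes back to the route at 11.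

**Step 11.** Carbon–carbon bond formation at C6 may be slow or fail, because C6 is β,β-disubstituted and flanked by the quaternary C7. Methyl transfer from aluminium, 1,2-addition or recovered 13 would then result.
Fallback: change the nucleophile class to a stoichiometric lithium diorganocuprate with silyl chloride acceleration. Setting out from 16, iodinolysis (I2, THF, −30 °C) gives dienyl iodide F4 with retention of geometry. Halogen–lithium exchange (t-BuLi, Et2O, −78 °C) and CuI give lithium bis(dienyl)cuprate F5. With Me3SiCl in THF (−78 → −20 °C), F5 adds to 13 and is trapped directly as the silyl enol ether, coming back to the route at 18.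

**Step 6.** Closure of the strained trans-fused cyclopentene onto the hindered 1,1-disubstituted alkene may be slow. Intermolecular metathesis through the propenyl group, or ring-opening metathesis through the cis-disubstituted C5=C6 enone alkene, could then compete.
Fallback: change the order so that C5=C6 is trisubstituted before metathesis. Setting out from 10, the conditions of step 7 give monocyclic enol ether F6 and the conditions of step 8 give monocyclic β-methyl enone F7 (identical with A4). Metathesis of F7 with the same catalyst, in toluene at 80 °C if needed since no competing alkene remains, comes back to the route at 13.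

**Step 14.** Lewis acid or adventitious triflic acid could trigger attack of the liberated carboxyl on C4=C5 or on the diene (lactonisation), or isomerise the diene.
Fallback: replace ionisation by reduction and re-oxidation. Setting out from 21, LiAlH4 (THF, reflux) reduces the hindered ester to primary alcohol F8. The periodinane DMP (CH2Cl2, NaHCO3) gives aldehyde F9. Pinnick oxidation (NaClO2, NaH2PO4, 2-methylbut-2-ene, t-BuOH/H2O) comes back to the route at 23.

## Further compounds

F1 | step 5 | tert-butyl (1S,6R)-6-(but-1-en-2-yl)-1-methyl-4-[(trimethylsilyl)oxy]cyclohexa-2,4-diene-1-carboxylate | C1=CC(O[Si](C)(C)C)=C[C@H](C(=C)CC)[C@@]1(C)C(=O)OC(C)(C)C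
F2 | step 5 | (E)-but-2-en-1-yl methyl carbonate | C/C=C/COC(=O)OC
F3 | step 5 | tert-butyl (1S,5S,6R)-5-[(2R)-but-3-en-2-yl]-6-(but-1-en-2-yl)-1-methyl-4-oxocyclohex-2-ene-1-carboxylate | C1=CC(=O)[C@@H]([C@H](C)C=C)[C@H](C(=C)CC)[C@@]1(C)C(=O)OC(C)(C)C
F4 | step 11 | [(1E,3E)-4-iodo-3-methylbuta-1,3-dien-1-yl]benzene | I/C=C(C)/C=C/c1ccccc1
F5 | step 11 | lithium bis[(1E,3E)-2-methyl-4-phenylbuta-1,3-dien-1-yl]cuprate | [Li+].c1ccccc1/C=C/C(C)=C/[Cu-]/C=C(C)/C=C/c1ccccc1
F6 | step 6 | tert-butyl 6-(but-1-en-2-yl)-1,2-dimethyl-5-[(2R,3E)-pent-3-en-2-yl]-4-[(trimethylsilyl)oxy]cyclohex-3-ene-1-carboxylate, ring configured as 10, new methyl trans to the C7 methyl | C[C@H]1C=C(O[Si](C)(C)C)[C@@H]([C@H](C)/C=C/C)[C@H](C(=C)CC)[C@@]1(C)C(=O)OC(C)(C)C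
F7 | step 6 | tert-butyl 6-(but-1-en-2-yl)-1,2-dimethyl-4-oxo-5-[(2R,3E)-pent-3-en-2-yl]cyclohex-2-ene-1-carboxylate, configured as 10 | CC1=CC(=O)[C@@H]([C@H](C)/C=C/C)[C@H](C(=C)CC)[C@@]1(C)C(=O)OC(C)(C)C
F8 | step 14 | {(3R,3aS,6S,7R,7aR)-1-ethyl-3,4,6,7-tetramethyl-6-[(1E,3E)-2-methyl-4-phenylbuta-1,3-dien-1-yl]-3a,6,7,7a-tetrahydro-3H-inden-7-yl}methanol | CCC1=C[C@@H](C)[C@@H]2C(C)=C[C@](C)(/C=C(C)/C=C/c3ccccc3)[C@](C)(CO)[C@@H]12
F9 | step 14 | (3R,3aS,6S,7R,7aR)-1-ethyl-3,4,6,7-tetramethyl-6-[(1E,3E)-2-methyl-4-phenylbuta-1,3-dien-1-yl]-3a,6,7,7a-tetrahydro-3H-indene-7-carbaldehyde | CCC1=C[C@@H](C)[C@@H]2C(C)=C[C@](C)(/C=C(C)/C=C/c3ccccc3)[C@](C)(C=O)[C@@H]12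
A1 | alternative 1 | ring B C4 ketone, methyl ester, configured as the target | CCC1=C[C@@H](C)[C@@H]2C(=O)C[C@](C)(/C=C(C)/C=C/c3ccccc3)[C@](C)(C(=O)OC)[C@@H]12
A2 | alternative 1 | methyl 2-{2-ethyl-4-methyl-5-[(2Z,4E,6E)-3,5-dimethyl-7-phenylhepta-2,4,6-trienoyl]cyclopent-2-en-1-yl}propanoate, ring A configured as the target | CCC1=C[C@@H](C)[C@H](C(=O)/C=C(C)\C=C(C)\C=C\c2ccccc2)[C@H]1C(C)C(=O)OC
A3 | alternative 2 | trans-fused bicyclic β-methyl enone, tert-butyl ester (same structure as 13) | CCC1=C[C@@H](C)[C@@H]2C(=O)C=C(C)[C@](C)(C(=O)OC(C)(C)C)[C@@H]12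
A4 | alternative 2 | monocyclic β-methyl enone with butenyl on C7a and pentenyl on C3a, tert-butyl ester | CC1=CC(=O)[C@@H]([C@H](C)/C=C/C)[C@H](C(=C)CC)[C@@]1(C)C(=O)OC(C)(C)C
A5 | alternative 3 | tert-butyl 1,2-dimethyl-4-oxocyclohex-2-ene-1-carboxylate (C7 set) | CC1=CC(=O)CC[C@@]1(C)C(=O)OC(C)(C)C
A6 | alternative 3 | tert-butyl 2-methyl-3-oxobutanoate | CC(=O)C(C)C(=O)OC(C)(C)C
A7 | alternative 3 | but-3-en-2-one | CC(=O)C=C
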